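The data were computed for an exercise.

4 questions stand on this flask: how high the target peaks, when, and how long it stays near that peak.

| setting | Wednesday's | Sunday's | flask |
|---|---|---|---|
| substrate | 57 mM | 90 mM | 41 mM |
| partner | 20.5 mM | 20.5 mM | 20.5 mM |
| second reagent | 61.5 mM | 61.5 mM | 61.5 mM |
| third reagent | 45.1 mM | 45.1 mM | 45.1 mM |
| remark | run made earlier | run made earlier |  |
| time |  |  | 15 d |

| run | time / d | target / % |
|---|---|---|
| Wednesday's | 0.167 | 9.6 |
| Wednesday's | 0.500 | 17.4 |
| Wednesday's | 1.25 | 9.0 |
| Wednesday's | 4.00 | 0.3 |
| Wednesday's | 12.0 | 0.4 |
| Sunday's | 0.167 | 6.9 |
| Sunday's | 0.500 | 7.4 |
| Sunday's | 1.25 | 1.0 |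
| Sunday's | 4.00 | 0.3 |
| Sunday's | 12.0 | 0.1 |

(scatter of a reading: 0.3 percentage points)

- the best time, 15 d at the latest, for target
- the amount of target, in percent of the substrate charged, at that time
- earliest time at which at least nineteen twentieths of that best amount are there, in d
- latest time at which they still are, in d



We build the flask up one process at a time. First comes the main step alone, which we assume to be substrate and partner giving target, one to one. Here c_partner lies below c_substrate, so partner is the limiting reagent. The ceiling is c_partner/c_substrate, or 50.0% of the substrate charged.

Next comes the loss. At 1.25 d, Sunday's run, with more substrate, holds less target than Wednesday's, 1.0% against 9.0%. So we let substrate consume target too. Making and losing target then both carry c_substrate, which cancels from their ratio. We therefore count by the fraction of partner left, not by time. On that clock, our picture gives the same target curve whatever the substrate charge, while substrate lasts.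

Wednesday's highest reading gives 48.4% for the partner yield, the share of the partner charge standing as target at the peak. Applied to the ceiling, it gives 24.2% for this flask.

Last comes the clock itself. Partner goes at a rate proportional to c_substrate, so we scale Wednesday's 0.500 d by the substrate charges. That puts this flask's peak near 0.695 d. The same scaling puts Sunday's peak near 0.317 d, between its readings at 0.167 d and 0.500 d. Sunday's readings fall on either side of that time and do not show its peak, so we take no partner yield from them. The fall of substrate during the run would stretch our time, and we leave that out of the number.

The forecast says 30% at 1 d, with a window from 0.7 d to 1.4 d. It reasons: “Substrate depletion matters more at only two equivalents, so the loss slows further”. Our height is lower and our time earlier.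

The flask gives 26.2% at 0.643 d, and stays within the margin from 0.457 d to 0.920 d.

    substrate + partner → intermediate A (k = 0.100 M⁻¹ min⁻¹)
    second reagent + intermediate A → intermediate B (k = 0.442 M⁻¹ min⁻¹)
    substrate + target → side product (k = 0.0388 M⁻¹ min⁻¹)
    third reagent → decomposed reagent (k = 1.56 × 10⁻⁴ min⁻¹)
    third reagent + intermediate B → target (k = 0.154 M⁻¹ min⁻¹)

At its peak this flask holds 52.4% of its partner charge as target, against the 48.4% read from Wednesday's run. The scheme also spends one third reagent per target. So we repeat the reckoning on the neighbour charged with 18 mM of third reagent, below c_partner. Its ceiling becomes 43.9% of the substrate charged, and the partner yield gives 21.2%. That neighbour reaches 17.9%. At 15.0 d it has 0% of its third reagent left, and intermediate B holds 12.0% of the substrate charged.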